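Assumption: the SMILES is read as the (2R,5R)-oxanone with both side-chain alkenes E; both enantiomers of Ipc2BCl are taken as purchasable reagents.

**Retrosynthetic overview**
- The target is cut in the middle of the side chain, at the bond between the ketone carbon and the enone CH. A Nozaki–Hiyama–Kishi coupling joins a C14 aryl aldehyde and a C14 alkenyl iodide that already carries the oxanone; oxidation and desilylation finish.
- Aldehyde half: the aryl–CH2 bond comes from copper-catalysed allylation of an aryllithium with an (E)-allylic bromide. The arene comes from o-cresol (ortho-bromination, O-methylation, C–H borylation/oxidation); the bromide from but-3-yn-1-ol (carboalumination).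
- Iodide half: the ring C–O bond comes from 6-exo alkoxymercuration of a tertiary alcohol onto an isopropenyl group. The ring C4–C5 bond comes from an Ipc-boron aldol of a methyl ketone with methacrolein, which sets C-5.
- Methyl ketone: Seebach alkylation of the (S)-lactic acid dioxolanone sets the quaternary C-2, using (E)-1,5-diiodo-2-methylpent-1-ene from pent-4-yn-1-ol.
- Ring order: the arene is carried from o-cresol, the dioxolanone is a temporary auxiliary ring, and the oxanone is the only ring built (step 19), before the fragment coupling.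

**Aryl aldehyde half**

Step 1
Reactants: 1 o-cresol (2-methylphenol)
Product: 2 2-bromo-6-methylphenol
Conditions: NBS (1.0 equiv), i-Pr2NH (10 mol %), CH2Cl2, 0 °C to rt
Reagents that add atoms: N-bromosuccinimide, O=C1CCC(=O)N1Br
Why: Amine-catalysed electrophilic aromatic bromination of a phenol is ortho-selective (the N-bromoamine is delivered through a hydrogen bond to OH), and the methyl group blocks the other ortho site.

Step 2
Reactants: 2 2-bromo-6-methylphenol
Product: 3 1-bromo-2-methoxy-3-methylbenzene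
Conditions: MeI, K2CO3, acetone, reflux
Reagents that add atoms: iodomethane, CI
Why: Williamson ether synthesis of the phenoxide with a reactive methyl electrophile.

Step 3
Reactants: 3 1-bromo-2-methoxy-3-methylbenzene
Product: 5 3-bromo-4-methoxy-5-methylphenol, via arylboronate 4 (not isolated)
Conditions: [Ir(OMe)(cod)]2 (1.5 mol %), 4,4'-di-tert-butyl-2,2'-bipyridine (3 mol %), B2pin2 (0.6 equiv), THF, 80 °C; then Oxone (2KHSO5·KHSO4·K2SO4), acetone/H2O, rt
Reagents that add atoms: potassium peroxymonosulfate (active part of Oxone), [K+].[O-]S(=O)(=O)OO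
Why: Iridium-catalysed C–H borylation is sterically controlled and takes the only C–H with no ortho substituent (para to OMe), and one-pot oxidation of the C–B bond gives the phenol (borylation–oxidation).

Step 4
Reactants: 5 3-bromo-4-methoxy-5-methylphenol
Product: 6 (3-bromo-4-methoxy-5-methylphenoxy)(tert-butyl)dimethylsilane
Conditions: TBSCl, imidazole, DMF, rt
Reagents that add atoms: tert-butyldimethylsilyl chloride, CC(C)(C)[Si](C)(C)Cl
Why: Standard silylation of an unhindered phenol, giving an ether that survives organolithium, chromium and mild acid steps.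

Step 5
Reactants: 7 but-3-yn-1-ol
Product: 8 (but-3-yn-1-yloxy)(tert-butyl)dimethylsilane
Conditions: TBSCl, imidazole, CH2Cl2, rt
Reagents that add atoms: tert-butyldimethylsilyl chloride, CC(C)(C)[Si](C)(C)Cl
Why: Silylation of the primary alcohol so that the alkyne can be carbometalated and the two chain ends later told apart.

Step 6
Reactants: 8 (but-3-yn-1-yloxy)(tert-butyl)dimethylsilane
Product: 10 (2E)-5-(tert-butyldimethylsilyloxy)-3-methylpent-2-en-1-ol, via alkenylalane 9 (not isolated)
Conditions: AlMe3 (2.5 equiv), Cp2ZrCl2 (25 mol %), CH2Cl2, 0 °C to rt; evaporate volatiles; n-BuLi, THF/hexane, −30 °C; (CH2O)n, rt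
Reagents that add atoms: trimethylaluminium, C[Al](C)C; formaldehyde (as paraformaldehyde), C=O
Why: Negishi zirconium-catalysed carboalumination adds Me and Al syn across the terminal alkyne with Al on the terminal carbon, and hydroxymethylation of the alanate with retention fixes the E-trisubstituted alkene.

Step 7
Reactants: 10 (2E)-5-(tert-butyldimethylsilyloxy)-3-methylpent-2-en-1-ol
Product: 11 {[(3E)-5-bromo-3-methylpent-3-en-1-yl]oxy}(tert-butyl)dimethylsilane
Conditions: CBr4, PPh3, CH2Cl2, 0 °C; used at once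
Reagents that add atoms: carbon tetrabromide, BrC(Br)(Br)Br
Why: Appel bromination converts the primary allylic alcohol into the bromide under neutral conditions without allylic transposition or loss of the E geometry.

Step 8
Reactants: 6 (3-bromo-4-methoxy-5-methylphenoxy)(tert-butyl)dimethylsilane; 11 {[(3E)-5-bromo-3-methylpent-3-en-1-yl]oxy}(tert-butyl)dimethylsilane
Product: 13 tert-butyl{[(3E)-5-[5-(tert-butyldimethylsilyloxy)-2-methoxy-3-methylphenyl]-3-methylpent-3-en-1-yl]oxy}dimethylsilane, via aryllithium 12 (not isolated)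
Conditions: n-BuLi (1.05 equiv), THF, −78 °C; CuBr·SMe2 (10 mol %); then 11, −78 to 0 °C
Reagents that add atoms: none
Why: Bromine–lithium exchange followed by copper-catalysed SN2 allylation at the unhindered primary terminus of the γ,γ-disubstituted allylic bromide, which keeps the E alkene.

Step 9
Reactants: 13 bis-silyl ether from step 8
Product: 14 (3E)-5-[5-(tert-butyldimethylsilyloxy)-2-methoxy-3-methylphenyl]-3-methylpent-3-en-1-ol
Conditions: camphorsulfonic acid (10 mol %), MeOH/CH2Cl2, 0 °C
Reagents that add atoms: none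
Why: Acid-catalysed methanolysis cleaves a primary alkyl silyl ether much faster than an aryl silyl ether (selective desilylation).

Step 10
Reactants: 14 homoallylic alcohol from step 9
Product: 15 (3E)-5-[5-(tert-butyldimethylsilyloxy)-2-methoxy-3-methylphenyl]-3-methylpent-3-enal
Conditions: IBX, DMSO/THF, rt; used crude within hours
Reagents that add atoms: none
Why: IBX oxidation is neutral and base-free, so the β,γ-unsaturated aldehyde is formed without migration of the alkene into conjugation.

**Alkenyl iodide half**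

Step 11
Reactants: 16 pent-4-yn-1-ol
Product: 18 (4E)-5-iodo-4-methylpent-4-en-1-ol, via alkenylalane 17 (not isolated)
Conditions: AlMe3 (3 equiv), Cp2ZrCl2 (25 mol %), CH2Cl2, 0 °C to rt; then I2, THF, −30 to 0 °C
Reagents that add atoms: trimethylaluminium, C[Al](C)C; iodine, II
Why: Negishi carboalumination–iodinolysis gives the (E)-2-methylalk-1-enyl iodide by syn methylalumination and iodination with retention.

Step 12
Reactants: 18 (4E)-5-iodo-4-methylpent-4-en-1-ol
Product: 19 (1E)-1,5-diiodo-2-methylpent-1-ene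
Conditions: I2, PPh3, imidazole, CH2Cl2, 0 °C to rt
Reagents that add atoms: iodine, II
Why: Appel-type iodination of the primary alcohol leaves the alkenyl iodide untouched.

Step 13
Reactants: 20 (S)-lactic acid
Product: 21 (2S,5S)-2-tert-butyl-5-methyl-1,3-dioxolan-4-one
Conditions: pivalaldehyde, p-TsOH (cat.), H2SO4 (cat.), pentane, reflux (Dean–Stark); recrystallise at −78 °C
Reagents that add atoms: pivalaldehyde, CC(C)(C)C=O
Why: Acid-catalysed acetalisation (Seebach dioxolanone) gives mainly the cis acetal, purified by crystallisation, so the lactate stereocentre is relayed to the acetal carbon.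

Step 14
Reactants: 21 (2S,5S)-2-tert-butyl-5-methyl-1,3-dioxolan-4-one; 19 (1E)-1,5-diiodo-2-methylpent-1-ene
Product: 23 (2S,5R)-2-tert-butyl-5-[(4E)-5-iodo-4-methylpent-4-en-1-yl]-5-methyl-1,3-dioxolan-4-one, via lithium enolate 22 (not isolated)
Conditions: LiN(i-Pr)2 (1.1 equiv), THF, −78 °C; then 19 (1.2 equiv), DMPU, −78 to −30 °C
Reagents that add atoms: none
Why: Seebach self-regeneration of stereocentres: the enolate is alkylated at the primary iodide on the face anti to the tert-butyl group, which sets the quaternary centre as R (the later ring C-2).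

Step 15
Reactants: 23 alkylated dioxolanone from step 14
Product: 24 (2R,6E)-2-hydroxy-7-iodo-N-methoxy-N,2,6-trimethylhept-6-enamide
Conditions: MeNH(OMe)·HCl (3 equiv), AlMe3 (3 equiv), CH2Cl2, 0 °C to rt
Reagents that add atoms: N,O-dimethylhydroxylamine hydrochloride, Cl.CNOC
Why: Weinreb aminolysis of the activated acylal by the aluminium amide opens the auxiliary ring and releases pivalaldehyde without touching the quaternary centre.

Step 16
Reactants: 24 Weinreb amide from step 15
Product: 25 (3R,7E)-3-hydroxy-8-iodo-3,7-dimethyloct-7-en-2-one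
Conditions: MeMgBr (3.5 equiv), THF, 0 °C
Reagents that add atoms: methylmagnesium bromide, C[Mg]Br
Why: Grignard addition to a Weinreb amide stops at the chelated tetrahedral intermediate and gives the methyl ketone on work-up.

Step 17
Reactants: 25 hydroxy ketone from step 16
Product: 26 (3R,7E)-8-iodo-3,7-dimethyl-3-(trimethylsilyloxy)oct-7-en-2-one
Conditions: TMSCl, imidazole, DMF, 0 °C to rt
Reagents that add atoms: chlorotrimethylsilane, C[Si](C)(C)Cl
Why: Silylation masks the tertiary hydroxyl so that it does not consume the boron reagent in the aldol.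

Step 18
Reactants: 26 TMS-protected methyl ketone; 27 methacrolein (2-methylprop-2-enal)
Product: 30 (3R,6R,10E)-3,6-dihydroxy-11-iodo-2,6,10-trimethylundeca-1,10-dien-5-one, via boron enolate 28 (not isolated), via TMS aldol 29 (not isolated)
Conditions: Ipc2BCl (from α-pinene, 1.5 equiv, enantiomer giving the drawn C-3 configuration), Et3N (2 equiv), Et2O, 0 °C; 27 (3 equiv), −78 to −20 °C; H2O2, MeOH, pH 7 buffer (NaH2PO4/Na2HPO4), 0 °C; then citric acid (cat.), MeOH, rt; chromatography removes the minor 3-epimer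
Reagents that add atoms: none
Why: Paterson boron aldol of a methyl ketone: the Ipc2B enolate (only the methyl side can enolise) is expected to add to the Re face of methacrolein under reagent control to set the (3R)-carbinol, and mild acid methanolysis then frees the tertiary hydroxyl.

Step 19
Reactants: 30 diol ketone from step 18
Product: 32 (2R,5R)-5-hydroxy-2-[(4E)-5-iodo-4-methylpent-4-en-1-yl]-2,6,6-trimethyloxan-3-one, via organomercurial 31 (not isolated)
Conditions: Hg(O2CCF3)2 (1.1 equiv), CH2Cl2, 0 °C; then NaBH4 (0.5 equiv), aq. NaOH, THF, −20 °C, 5 min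
Reagents that add atoms: none
Why: Intramolecular alkoxymercuration–demercuration: the tertiary hydroxyl adds 6-exo to the Markovnikov carbon of the isopropenyl group (the iodoalkene is too electron-poor to compete), and the C–Hg bond is reduced faster than the hindered ketone; no stereocentre is made or touched, since the new ring carbon ends as CMe2.

Step 20
Reactants: 32 hydroxy oxanone from step 19
Product: 33 (2R,5R)-2-[(4E)-5-iodo-4-methylpent-4-en-1-yl]-2,6,6-trimethyl-5-(triethylsilyloxy)oxan-3-one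
Conditions: TESOTf, 2,6-lutidine, CH2Cl2, −78 °C
Reagents that add atoms: triethylsilyl trifluoromethanesulfonate, CC[Si](CC)(CC)OS(=O)(=O)C(F)(F)F
Why: Silylation of the hindered secondary alcohol protects it from the later oxidation and blocks retro-aldol or dehydration of the β-hydroxy ketone.

**Coupling and end game**

Step 21
Reactants: 15 aryl aldehyde (1.3 equiv); 33 alkenyl iodide
Product: 35 (2R,5R)-2-[(4E,8E)-10-[5-(tert-butyldimethylsilyloxy)-2-methoxy-3-methylphenyl]-6-hydroxy-4,8-dimethyldeca-4,8-dien-1-yl]-2,6,6-trimethyl-5-(triethylsilyloxy)oxan-3-one (both carbinol epimers), via alkenylchromium 34 (not isolated)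
Conditions: CrCl2 (6 equiv), NiCl2 (2 mol %), DMSO/THF, rt
Reagents that add atoms: none
Why: Nozaki–Hiyama–Kishi coupling: the alkenylchromium formed with retention of the E geometry adds to the aldehyde only, sparing the hindered ring ketone and both silyl ethers; the new carbinol is unselective and is erased in step 22.

Step 22
Reactants: 35 allylic alcohol from step 21
Product: 36 (2R,5R)-2-[(4E,8E)-10-[5-(tert-butyldimethylsilyloxy)-2-methoxy-3-methylphenyl]-4,8-dimethyl-6-oxodeca-4,8-dien-1-yl]-2,6,6-trimethyl-5-(triethylsilyloxy)oxan-3-one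
Conditions: IBX (1.5 equiv), DMSO/THF, rt
Reagents that add atoms: none
Why: Neutral IBX oxidation of the allylic alcohol gives the enone without moving the β,γ-alkene into conjugation.

Step 23
Reactants: 36 bis-silylated dienone from step 22
Product: 37 (2R,5R)-5-hydroxy-2-[(4E,8E)-10-(5-hydroxy-2-methoxy-3-methylphenyl)-4,8-dimethyl-6-oxodeca-4,8-dien-1-yl]-2,6,6-trimethyloxan-3-one (CNP0268050.2)
Conditions: HF·pyridine, pyridine, THF, 0 °C to rt
Reagents that add atoms: none
Why: Buffered fluoride desilylation removes the aryl TBS and the secondary TES ethers under mildly acidic conditions that leave the skipped dienone and the β-hydroxy ketone intact.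

**Compound list**

1 | o-cresol (2-methylphenol) | Cc1ccccc1O | starting material
2 | 2-bromo-6-methylphenol | Cc1cccc(Br)c1O | intermediate
3 | 1-bromo-2-methoxy-3-methylbenzene | COc1c(C)cccc1Br | intermediate
4 | 2-(3-bromo-4-methoxy-5-methylphenyl)-4,4,5,5-tetramethyl-1,3,2-dioxaborolane | COc1c(C)cc(B2OC(C)(C)C(C)(C)O2)cc1Br | intermediate
5 | 3-bromo-4-methoxy-5-methylphenol | COc1c(C)cc(O)cc1Br | intermediate
6 | (3-bromo-4-methoxy-5-methylphenoxy)(tert-butyl)dimethylsilane | COc1c(C)cc(O[Si](C)(C)C(C)(C)C)cc1Br | intermediate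
7 | but-3-yn-1-ol | C#CCCO | starting material
8 | (but-3-yn-1-yloxy)(tert-butyl)dimethylsilane | C#CCCO[Si](C)(C)C(C)(C)C | intermediate
9 | [(1E)-4-(tert-butyldimethylsilyloxy)-2-methylbut-1-en-1-yl]dimethylalane | C[Al](C)/C=C(\C)CCO[Si](C)(C)C(C)(C)C | intermediate
10 | (2E)-5-(tert-butyldimethylsilyloxy)-3-methylpent-2-en-1-ol | OC/C=C(\C)CCO[Si](C)(C)C(C)(C)C | intermediate
11 | {[(3E)-5-bromo-3-methylpent-3-en-1-yl]oxy}(tert-butyl)dimethylsilane | BrC/C=C(\C)CCO[Si](C)(C)C(C)(C)C | intermediate
12 | [5-(tert-butyldimethylsilyloxy)-2-methoxy-3-methylphenyl]lithium | COc1c(C)cc(O[Si](C)(C)C(C)(C)C)cc1[Li] | intermediate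
13 | tert-butyl{[(3E)-5-[5-(tert-butyldimethylsilyloxy)-2-methoxy-3-methylphenyl]-3-methylpent-3-en-1-yl]oxy}dimethylsilane | COc1c(C)cc(O[Si](C)(C)C(C)(C)C)cc1C/C=C(\C)CCO[Si](C)(C)C(C)(C)C | intermediate
14 | (3E)-5-[5-(tert-butyldimethylsilyloxy)-2-methoxy-3-methylphenyl]-3-methylpent-3-en-1-ol | COc1c(C)cc(O[Si](C)(C)C(C)(C)C)cc1C/C=C(\C)CCO | intermediate
15 | (3E)-5-[5-(tert-butyldimethylsilyloxy)-2-methoxy-3-methylphenyl]-3-methylpent-3-enal | COc1c(C)cc(O[Si](C)(C)C(C)(C)C)cc1C/C=C(\C)CC=O | intermediate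
16 | pent-4-yn-1-ol | C#CCCCO | starting material
17 | dimethylaluminium (4E)-5-(dimethylalumanyl)-4-methylpent-4-en-1-olate | C[Al](C)/C=C(\C)CCCO[Al](C)C | intermediate
18 | (4E)-5-iodo-4-methylpent-4-en-1-ol | OCCC/C(C)=C/I | intermediate
19 | (1E)-1,5-diiodo-2-methylpent-1-ene | ICCC/C(C)=C/I | intermediate
20 | (S)-lactic acid | C[C@H](O)C(=O)O | starting material
21 | (2S,5S)-2-tert-butyl-5-methyl-1,3-dioxolan-4-one | C[C@@H]1O[C@H](C(C)(C)C)OC1=O | intermediate
22 | lithium (2S)-2-tert-butyl-5-methyl-1,3-dioxol-4-olate | CC1=C(O[Li])O[C@@H](C(C)(C)C)O1 | intermediate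
23 | (2S,5R)-2-tert-butyl-5-[(4E)-5-iodo-4-methylpent-4-en-1-yl]-5-methyl-1,3-dioxolan-4-one | C[C@]1(CCC/C(C)=C/I)O[C@H](C(C)(C)C)OC1=O | intermediate
24 | (2R,6E)-2-hydroxy-7-iodo-N-methoxy-N,2,6-trimethylhept-6-enamide | CON(C)C(=O)[C@](C)(O)CCC/C(C)=C/I | intermediate
25 | (3R,7E)-3-hydroxy-8-iodo-3,7-dimethyloct-7-en-2-one | CC(=O)[C@](C)(O)CCC/C(C)=C/I | intermediate
26 | (3R,7E)-8-iodo-3,7-dimethyl-3-(trimethylsilyloxy)oct-7-en-2-one | CC(=O)[C@](C)(O[Si](C)(C)C)CCC/C(C)=C/I | intermediate
27 | methacrolein (2-methylprop-2-enal) | C=C(C)C=O | starting material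
28 | diisopinocampheylboron enolate of 26 (hand of the Ipc groups not drawn) | C=C(OB(C1CC2CC(C1C)C2(C)C)C1CC2CC(C1C)C2(C)C)[C@](C)(O[Si](C)(C)C)CCC/C(C)=C/I | intermediate
29 | (3R,6R,10E)-3-hydroxy-11-iodo-2,6,10-trimethyl-6-(trimethylsilyloxy)undeca-1,10-dien-5-one | C=C(C)[C@H](O)CC(=O)[C@](C)(O[Si](C)(C)C)CCC/C(C)=C/I | intermediate
30 | (3R,6R,10E)-3,6-dihydroxy-11-iodo-2,6,10-trimethylundeca-1,10-dien-5-one | C=C(C)[C@H](O)CC(=O)[C@](C)(O)CCC/C(C)=C/I | intermediate
31 | {[(3R,6R)-3-hydroxy-6-[(4E)-5-iodo-4-methylpent-4-en-1-yl]-2,6-dimethyl-5-oxooxan-2-yl]methyl}mercury trifluoroacetate (divalent mercury, both C-2 epimers) | I/C=C(\C)CCC[C@@]1(C)OC(C)(C[Hg]OC(=O)C(F)(F)F)[C@H](O)CC1=O | intermediate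
32 | (2R,5R)-5-hydroxy-2-[(4E)-5-iodo-4-methylpent-4-en-1-yl]-2,6,6-trimethyloxan-3-one | I/C=C(\C)CCC[C@@]1(C)OC(C)(C)[C@H](O)CC1=O | intermediate
33 | (2R,5R)-2-[(4E)-5-iodo-4-methylpent-4-en-1-yl]-2,6,6-trimethyl-5-(triethylsilyloxy)oxan-3-one | I/C=C(\C)CCC[C@@]1(C)OC(C)(C)[C@H](O[Si](CC)(CC)CC)CC1=O | intermediate
34 | {(1E)-2-methyl-5-[(2R,5R)-2,6,6-trimethyl-3-oxo-5-(triethylsilyloxy)oxan-2-yl]pent-1-en-1-yl}chromium dichloride (trivalent chromium) | Cl[Cr](Cl)/C=C(\C)CCC[C@@]1(C)OC(C)(C)[C@H](O[Si](CC)(CC)CC)CC1=O | intermediate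
35 | (2R,5R)-2-[(4E,8E)-10-[5-(tert-butyldimethylsilyloxy)-2-methoxy-3-methylphenyl]-6-hydroxy-4,8-dimethyldeca-4,8-dien-1-yl]-2,6,6-trimethyl-5-(triethylsilyloxy)oxan-3-one (both carbinol epimers) | COc1c(C)cc(O[Si](C)(C)C(C)(C)C)cc1C/C=C(\C)CC(O)/C=C(\C)CCC[C@@]1(C)OC(C)(C)[C@H](O[Si](CC)(CC)CC)CC1=O | intermediate
36 | (2R,5R)-2-[(4E,8E)-10-[5-(tert-butyldimethylsilyloxy)-2-methoxy-3-methylphenyl]-4,8-dimethyl-6-oxodeca-4,8-dien-1-yl]-2,6,6-trimethyl-5-(triethylsilyloxy)oxan-3-one | COc1c(C)cc(O[Si](C)(C)C(C)(C)C)cc1C/C=C(\C)CC(=O)/C=C(\C)CCC[C@@]1(C)OC(C)(C)[C@H](O[Si](CC)(CC)CC)CC1=O | intermediate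
37 | (2R,5R)-5-hydroxy-2-[(4E,8E)-10-(5-hydroxy-2-methoxy-3-methylphenyl)-4,8-dimethyl-6-oxodeca-4,8-dien-1-yl]-2,6,6-trimethyloxan-3-one | COc1c(C)cc(O)cc1C/C=C(\C)CC(=O)/C=C(\C)CCC[C@@]1(C)OC(C)(C)[C@H](O)CC1=O | target

**Totals**

Total step count: 23.
Longest linear sequence: 12 steps (16 → 18 → 19 → 23 → 24 → 25 → 26 → 30 → 32 → 33 → 35 → 36 → 37; steps 11, 12 and 14 to 23).

**Three steps most likely to fail**

Step 18 (boron aldol). Ipc control with methyl ketones is only moderate, the facial sense is settled by one calibration run, and the α-silyloxy quaternary centre may help or oppose it.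

Step 19 (alkoxymercuration–demercuration). The borohydride may reduce the ring ketone along with the C–Hg bond. The fallback sets out from 30. TESCl, imidazole, DMF, 0 °C silylates only the secondary allylic hydroxyl and gives the mono-TES ether F1. Hg(O2CCF3)2 in CH2Cl2 closes the ring to the organomercurial F2. Excess NaBH4 in aq. NaOH then removes mercury and is allowed to reduce the ketone as well, giving the oxan-3-ol F3 as both C-3 epimers. IBX in DMSO reoxidises F3 to 33, where the route is rejoined; step 20 is then not needed.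

Step 21 (Nozaki–Hiyama–Kishi coupling). The β,γ-unsaturated aldehyde 15 may isomerise or enolise on the Lewis-acidic chromium salts, and the trisubstituted alkenyl iodide is slow. The fallback sets out from 15 and 33. NaClO2, NaH2PO4, 2-methylbut-2-ene, t-BuOH/H2O oxidises 15 to the β,γ-unsaturated acid F4. 1-Chloro-N,N,2-trimethylprop-1-en-1-amine in CH2Cl2 converts it under neutral conditions into the acid chloride F5. Separately, 33 with Me3SnSnMe3 and Pd(PPh3)4 in toluene at 80 °C gives the alkenylstannane F6. A Stille acylation of F5 with F6 (Pd2(dba)3, tri(2-furyl)phosphine, THF, 50 °C) gives the dienone 36 directly, where the route is rejoined; steps 21 and 22 fall away.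

**Further compounds**

F1 | step 19 | (3R,6R,10E)-6-hydroxy-11-iodo-2,6,10-trimethyl-3-(triethylsilyloxy)undeca-1,10-dien-5-one | C=C(C)[C@H](O[Si](CC)(CC)CC)CC(=O)[C@](C)(O)CCC/C(C)=C/I
F2 | step 19 | {[(3R,6R)-6-[(4E)-5-iodo-4-methylpent-4-en-1-yl]-2,6-dimethyl-5-oxo-3-(triethylsilyloxy)oxan-2-yl]methyl}mercury trifluoroacetate (divalent mercury, both C-2 epimers) | I/C=C(\C)CCC[C@@]1(C)OC(C)(C[Hg]OC(=O)C(F)(F)F)[C@H](O[Si](CC)(CC)CC)CC1=O
F3 | step 19 | (2R,5R)-2-[(4E)-5-iodo-4-methylpent-4-en-1-yl]-2,6,6-trimethyl-5-(triethylsilyloxy)oxan-3-ol, both C-3 epimers | I/C=C(\C)CCC[C@@]1(C)OC(C)(C)[C@H](O[Si](CC)(CC)CC)CC1O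
F4 | step 21 | (3E)-5-[5-(tert-butyldimethylsilyloxy)-2-methoxy-3-methylphenyl]-3-methylpent-3-enoic acid | COc1c(C)cc(O[Si](C)(C)C(C)(C)C)cc1C/C=C(\C)CC(=O)O
F5 | step 21 | (3E)-5-[5-(tert-butyldimethylsilyloxy)-2-methoxy-3-methylphenyl]-3-methylpent-3-enoyl chloride | COc1c(C)cc(O[Si](C)(C)C(C)(C)C)cc1C/C=C(\C)CC(=O)Cl
F6 | step 21 | (2R,5R)-2,6,6-trimethyl-2-[(4E)-4-methyl-5-(trimethylstannyl)pent-4-en-1-yl]-5-(triethylsilyloxy)oxan-3-one | C[Sn](C)(C)/C=C(\C)CCC[C@@]1(C)OC(C)(C)[C@H](O[Si](CC)(CC)CC)CC1=O
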